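If this flask were to stay as still as the north-west run, its [free catalyst] would have to sit barely above its [impurity], as that run's did, at 25 µM against 24 µM.

all flasks: impurity 24 µM

| charge | left-handed substrate | right-handed substrate | solid reagent | free catalyst | remark | time |
|---|---|---|---|---|---|---|
| north-west | 1 mM | 1 mM | 3 mM | 25 µM | run made earlier |  |
| north-east | 1 mM | 1 mM | 3 mM | 100 µM | run made earlier |  |
| flask | 1.0 mM | 1.0 mM | 3.00 mM | 50 µM |  | 5.0 min |

- north-west (time / min: left-handed substrate / %, left-handed product / %): 0.250: 50.1, 0; 0.417: 50.2, 0.5; 0.833: 49.4, 0; 1.50: 49.6, 0; 3.00: 50.1, 1.0
- north-east (time / min: left-handed substrate / %, left-handed product / %): 0.250: 49.5, 0; 0.833: 47.6, 0.8; 1.33: 46.7, 2.9; 2.00: 45.0, 4.4; 3.00: 41.8, 6.9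

(each reading ± 0.5 percentage points)

- free catalyst is single-handed; left-handed substrate and right-handed substrate are mirror images of each other, charged as a racemate, each of them at the stated concentration
- given per volume of solution although it is solid: solid reagent
- at the start none of the solid reagent is in solution

* share of the left-handed substrate and right-handed substrate together used up at 5.0 min
* left-handed product at 5.0 min, in percent of the left-handed substrate and right-handed substrate together charged
* amount of left-handed product if the flask were left three thousand times as long, in percent of the left-handed substrate and right-handed substrate together charged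

At 3.00 min the north-west run still read 50.1 % left-handed substrate, while the north-east run had fallen to 41.8 %. I took this to mean that the impurity kills free catalyst one for one. So I carried one quantity: the surviving share, the part of the charged free catalyst left once the impurity has taken its own amount, 52.0 % in this flask. The same count gave 4.00 % for the north-west run and 76.0 % for the north-east run. This flask therefore stood well clear of the still case, with 26.0 µM surviving, a third of the north-east amount. Left-handed substrate is 50.0 % of the charge, so I expected about that much left-handed product in the long run. Neither earlier run reports right-handed substrate, so my own count gave no figure for conversion, and I put no figure of my own on the product at 5.0 min either.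

The forecast gave 5 % used up, 4.3 % left-handed product and 48 % in the long run, holding: “any right-handed loss is assumed small”.

The flask gave 33.9 % used up, 9.31 % left-handed product and 50.0 % in the long run.

    free catalyst + left-handed substrate ⇌ catalyst intermediate A (K = 570 L mol⁻¹, k = 2200 L mol⁻¹ s⁻¹)
    free catalyst + right-handed substrate ⇌ catalyst intermediate B (K = 5000 L mol⁻¹, k = 83000 L mol⁻¹ s⁻¹)
    partner + catalyst intermediate A → free catalyst + left-handed product (k = 4700 L mol⁻¹ s⁻¹)
    partner + catalyst intermediate B → free catalyst + right-handed product (k = 1600 L mol⁻¹ s⁻¹)
    solid reagent ⇌ partner, rate k5*(cs5 - [partner]) while solid is left; crystals form when [partner] > cs5 (solubility = 0.350 mM, k = 0.00890 s⁻¹)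
    partner ⇌ dormant form (K = 1.10, k = 0.270 s⁻¹)
    free catalyst + impurity → spent catalyst (k = 2.60 × 10⁵ L mol⁻¹ s⁻¹)

At 5.00 min the flask held 0 % impurity, the limiting reagent of that poisoning, and 48.0 % spent catalyst, while catalyst intermediate A, catalyst intermediate B and free catalyst added up to 52.0 %, matching the surviving share. At 2.43 min the forward step alone gave right-handed substrate a half-life of 1.7 s, far shorter than the 1.1 min of left-handed substrate. By 5.00 min the flask kept 51 % of its right-handed substrate, less than the 81 % of its left-handed substrate. For the neighbour flask charged with 85.0 µM the surviving share comes to 71.8 %, and its three working forms added up to 71.8 % at 5.00 min.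

(The numbers in the tables come from a simulation with made-up constants.)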